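The chroman is opened by a retro-hetero-Diels–Alder cut into (−)-β-pinene and the alkylidene trione from syncarpic acid and isovaleraldehyde. The plan rests on how the pinane is made. Its ring C1–C2–C3–C4–C5–C7 grows out of a cyclopentane. In a 3,3-dimethylnorbornane with silyloxy at the bridgehead (future spiro carbon C2) and an endo triflate next to it (future C1), the CH2 bridge C7 migrates from C2 to C1. This single semipinacol shift exploits that C1 carries both one-carbon bridges. It expands one cyclopentane to the six-membered ring, contracts the other to the gem-dimethylcyclobutane and unveils the C2 ketone. The precursor derives from (−)-camphor.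

Key step: step 5

Remark: the terpene half of the target is numbered as a pinane (C2 spiro carbon, C1/C5 bridgeheads, C6 = CMe2, C7 = CH2 bridge). Compounds 2–7 are numbered as bicyclo[2.2.1]heptanes. Old C1, C2, C3, C4, C5, C6, C7 become pinane C2, C1, C6, C5, C4, C3, C7.

Step 1
Reactants: 1 (1S,4S)-(−)-camphor
Product: 2 (1S,4S)-3,3-dimethyl-2-methylidenebicyclo[2.2.1]heptan-1-yl trifluoromethanesulfonate
Conditions: Tf2O (1.2 equiv), 2,6-di-tert-butyl-4-methylpyridine (1.3 equiv), CH2Cl2, 0 °C → rt
Reagents that add atoms: triflic anhydride, O=S(=O)(OS(=O)(=O)C(F)(F)F)C(F)(F)F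
Why: O-triflylation of the ketone gives a 2-triflyloxy cation, a Wagner–Meerwein shift of camphor C6 from C1 to C2 turns the triflate-bearing carbon into a bridgehead and loss of a proton from the C10 methyl group ends the cascade, while camphor C4 is never touched, so its configuration fixes both stereocentres of 2.

Step 2
Reactants: 2 bridgehead triflate
Product: 3 (1S,4S)-3,3-dimethyl-2-methylidenebicyclo[2.2.1]heptan-1-ol
Conditions: LiAlH4, Et2O, 0 °C → rt; aqueous NaOH work-up
Reagents that add atoms: none
Why: the bridgehead carbon allows neither SN1 nor SN2 attack, so hydride attacks sulfur and cleaves the S–O bond (reductive detriflylation) with retention at C1.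

Step 3
Reactants: 3 bridgehead alcohol
Product: 4 triethyl{[(1S,4S)-3,3-dimethyl-2-methylidenebicyclo[2.2.1]heptan-1-yl]oxy}silane
Conditions: Et3SiCl, imidazole, 4-(dimethylamino)pyridine (cat.), DMF, rt → 40 °C
Reagents that add atoms: chlorotriethylsilane, CC[Si](Cl)(CC)CC
Why: silylation of a tied-back, sterically open bridgehead alcohol under basic conditions avoids the acid-triggered Wagner–Meerwein shift of 3, and the silyl ether later guarantees that only the C2 oxygen can be sulfonylated.

Step 4
Reactants: 4 silyl ether
Product: 6 (1S,2S,4S)-3,3-dimethyl-1-(triethylsilyloxy)bicyclo[2.2.1]heptan-2-ol (2-endo alcohol), via silyloxy ketone 5 (not isolated)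
Conditions: O3, CH2Cl2/MeOH, −78 °C; then NaBH4 (excess), −78 °C → rt
Reagents that add atoms: ozone, [O-][O+]=O
Why: ozonolysis removes the exocyclic CH2, and the borohydride work-up should reduce ketone 5 from the exo face, as with fenchone and other norbornan-2-ones that lack a syn-7 substituent, so the new C2 stereocentre carries an endo hydroxyl (2S).

Step 5
Reactants: 6 endo alcohol
Product: 8 (1R,5S)-6,6-dimethylbicyclo[3.1.1]heptan-2-one, (+)-nopinone, via endo triflate 7 (not isolated)
Conditions: Tf2O (1.2 equiv), pyridine (4 equiv), CH2Cl2, −40 °C → rt; 1 M HCl work-up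
Reagents that add atoms: none
Why: Triflation of the only free hydroxyl gives endo triflate 7, whose C2–O bond is antiperiplanar to the C1–C7 bond of the norbornane (C1–C6 is gauche), so ionisation is coupled to migration of C7 from C1 to C2 while the lone pair of the bridgehead silyloxy group turns C1 into a silyloxocarbenium ion, which loses its silyl group to triflate/pyridine and ends as the ketone. This is a semipinacol rearrangement of a vicinal silyloxy sulfonate; the closest known cases are the pinacol-type bridge shifts of bridgehead-alkoxy bicyclo[2.2.2]octan-2-yl sulfonates and the equally strain-raising contraction of 2-oxonorborn-1-yl triflates to bicyclo[2.1.1]hexanes. No ring is closed by a new external bond: the 1,2-shift expands the cyclopentane C1–C6–C5–C4–C7 by insertion of C2 to the cyclohexanone ring of 8 and at the same time contracts the cyclopentane C1–C2–C3–C4–C7 to the cyclobutane C2–C3–C4–C7. The one new stereocentre, C1 of 8 (old C2), forms with inversion at the migration terminus and, like C5 (old C4, never touched), is dictated by the cage, so (−)-camphor maps onto (1R,5S)-8. The step needs C7 to migrate rather than C6 or a methyl group, which the endo geometry of the leaving group secures, and it needs the leaving group on C2 and not on the bridgehead oxygen, which the silyl ether secures. The gain of the C=O bond and the triflate nucleofuge should pay for the extra strain of the bicyclo[3.1.1]heptane.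

Step 6
Reactants: 8 (+)-nopinone
Product: 9 (1S,5S)-6,6-dimethyl-2-methylidenebicyclo[3.1.1]heptane, (−)-β-pinene
Conditions: Ph3PCH3Br, KOtBu, THF, 0 °C → reflux; pentane extraction, careful concentration
Reagents that add atoms: methyltriphenylphosphonium bromide, C[P+](c1ccccc1)(c1ccccc1)c1ccccc1.[Br-]
Why: Wittig methylenation of a moderately hindered ketone whose two stereocentres are bridgeheads and cannot epimerise.

Step 7
Reactants: 10 2',4',6'-trihydroxyacetophenone
Product: 11 2-acetyl-3-hydroxy-4,4,6,6-tetramethylcyclohex-2-ene-1,5-dione (acetylsyncarpic acid)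
Conditions: MeI (6 equiv), NaOMe (5 equiv), MeOH, reflux; then aq. HCl
Reagents that add atoms: iodomethane, CI
Why: base-mediated exhaustive C-methylation dearomatises the acylphloroglucinol at its two free ring carbons.

Step 8
Reactants: 11 acetylsyncarpic acid
Product: 12 2,2,4,4-tetramethylcyclohexane-1,3,5-trione (syncarpic acid)
Conditions: 6 M HCl, reflux
Reagents that add atoms: none
Why: acid-promoted retro-Claisen deacylation of the tricarbonylmethane unit releases the parent cyclic trione.

Step 9
Reactants: 9 (−)-β-pinene; 12 syncarpic acid; 13 3-methylbutanal (isovaleraldehyde)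
Product: 15 (2R,4S,1'R,5'S)-4-isobutyl-6,6,6',6',8,8-hexamethyl-3,4-dihydrospiro[chromene-2,2'-bicyclo[3.1.1]heptane]-5,7(6H,8H)-dione (target), via alkylidene trione 14 (not isolated)
Conditions: ethylenediammonium diacetate (20 mol %), 4 Å molecular sieves, toluene, 50–60 °C; 12 and 13 (1.5 equiv each) added slowly to 9
Reagents that add atoms: none
Why: domino Knoevenagel condensation/inverse-electron-demand hetero-Diels–Alder reaction, in which 12 and 13 give heterodiene 14, the nucleophilic CH2 terminus of 9 bonds to the alkylidene carbon and the disubstituted carbon C2 to oxygen, the heterodiene approaches the alkene on the side of the CH2 bridge C7 (the syn methyl on C6 shields the other face, which sets 2R with oxygen anti to the CMe2 bridge), and the trione ring lies over the C3–C4 side rather than under C1/C7 with the isobutyl group in the outside position of the heterodiene, which sets 4S.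

Compound list
1 | (1S,4S)-(−)-camphor | C[C@]12CC[C@H](C1(C)C)CC2=O | starting material
2 | (1S,4S)-3,3-dimethyl-2-methylidenebicyclo[2.2.1]heptan-1-yl trifluoromethanesulfonate | C=C1C(C)(C)[C@H]2CC[C@]1(OS(=O)(=O)C(F)(F)F)C2 | intermediate
3 | (1S,4S)-3,3-dimethyl-2-methylidenebicyclo[2.2.1]heptan-1-ol | C=C1C(C)(C)[C@H]2CC[C@]1(O)C2 | intermediate
4 | triethyl{[(1S,4S)-3,3-dimethyl-2-methylidenebicyclo[2.2.1]heptan-1-yl]oxy}silane | C=C1C(C)(C)[C@H]2CC[C@]1(O[Si](CC)(CC)CC)C2 | intermediate
5 | (1S,4S)-3,3-dimethyl-1-(triethylsilyloxy)bicyclo[2.2.1]heptan-2-one | O=C1C(C)(C)[C@H]2CC[C@]1(O[Si](CC)(CC)CC)C2 | intermediate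
6 | (1S,2S,4S)-3,3-dimethyl-1-(triethylsilyloxy)bicyclo[2.2.1]heptan-2-ol (endo alcohol) | O[C@H]1C(C)(C)[C@H]2CC[C@]1(O[Si](CC)(CC)CC)C2 | intermediate
7 | (1S,2S,4S)-3,3-dimethyl-1-(triethylsilyloxy)bicyclo[2.2.1]heptan-2-yl trifluoromethanesulfonate (endo triflate) | O=S(=O)(O[C@H]1C(C)(C)[C@H]2CC[C@]1(O[Si](CC)(CC)CC)C2)C(F)(F)F | intermediate
8 | (1R,5S)-6,6-dimethylbicyclo[3.1.1]heptan-2-one, (+)-nopinone | O=C1CC[C@H]2C[C@@H]1C2(C)C | intermediate
9 | (1S,5S)-6,6-dimethyl-2-methylidenebicyclo[3.1.1]heptane, (−)-β-pinene | C=C1CC[C@H]2C[C@@H]1C2(C)C | intermediate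
10 | 2',4',6'-trihydroxyacetophenone | CC(=O)c1c(O)cc(O)cc1O | starting material
11 | acetylsyncarpic acid | CC(=O)C1=C(O)C(C)(C)C(=O)C(C)(C)C1=O | intermediate
12 | syncarpic acid | CC1(C)C(=O)CC(=O)C(C)(C)C1=O | intermediate
13 | 3-methylbutanal | CC(C)CC=O | starting material
14 | 2,2,4,4-tetramethyl-6-(3-methylbutylidene)cyclohexane-1,3,5-trione | CC(C)CC=C1C(=O)C(C)(C)C(=O)C(C)(C)C1=O | intermediate
15 | (2R,4S,1'R,5'S)-4-isobutyl-6,6,6',6',8,8-hexamethyl-3,4-dihydrospiro[chromene-2,2'-bicyclo[3.1.1]heptane]-5,7(6H,8H)-dione | CC(C)C[C@H]1C[C@@]2(CC[C@H]3C[C@@H]2C3(C)C)OC2=C1C(=O)C(C)(C)C(=O)C2(C)C | target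

Total step count: 9. Longest linear sequence: 7 (steps 1–6 and 9).

Steps most likely to fail

Step 5. Triflation of the crowded endo alcohol may be slow. Ionisation may also leak away from the C7 shift into unassisted cation chemistry, because the shift raises strain. The fallback sets out from 5, which is isolated by working up the ozonolysis of 4 with Me2S instead of NaBH4. Condensation with NH2OH·HCl in pyridine/EtOH gives the silyloxy ketone oxime F1. Reduction with LiAlH4 from the exo face gives the endo amine F2. Diazotisation with NaNO2 in aqueous AcOH then produces an endo diazonium ion that is again antiperiplanar to C1–C7. A Tiffeneau–Demjanov-type shift, driven by loss of nitrogen and accompanied by loss of the silyl group, returns to 8.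

Step 9. The heterodiene may be consumed by Michael addition of a second molecule of 12 or by an ene reaction. The alkene may isomerise under the mildly acidic catalysis. The orientation of the heterodiene over C3–C4 may be only modestly preferred, so that the C4 epimer has to be removed by chromatography. The fallback sets out from 12 and 13. They are condensed with piperidine in CH2Cl2 to the isolable Mannich base F3, which is freed from excess 12. F3 is then heated with 9 in toluene. Slow retro-Mannich elimination releases 14 at low stationary concentration, without free aldehyde or acid, and the cycloaddition comes back to the route at 15.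

Step 4. The hindered carbonyl oxide may undergo Criegee-type rearrangement or the alkene may be epoxidised. The one-pot borohydride reduction may also show poor facial selectivity or allow silyl migration to the new alkoxide. The fallback sets out from 4. Dihydroxylation with OsO4 (cat.)/N-methylmorpholine N-oxide from the exo face gives the vicinal diol F4. Cleavage with NaIO4 gives isolated 5. A separate reduction with the bulky hydride LiBH(s-Bu)3 in THF at −78 °C enforces exo attack and comes back to the route at 6.

Further compounds
F1 | step 5 | (1S,4S)-3,3-dimethyl-1-(triethylsilyloxy)bicyclo[2.2.1]heptan-2-one oxime | ON=C1C(C)(C)[C@H]2CC[C@]1(O[Si](CC)(CC)CC)C2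
F2 | step 5 | (1S,2S,4S)-3,3-dimethyl-1-(triethylsilyloxy)bicyclo[2.2.1]heptan-2-amine (endo amine) | N[C@H]1C(C)(C)[C@H]2CC[C@]1(O[Si](CC)(CC)CC)C2
F3 | step 9 | 3-hydroxy-4,4,6,6-tetramethyl-2-[3-methyl-1-(piperidin-1-yl)butyl]cyclohex-2-ene-1,5-dione (Mannich base) | CC(C)CC(N1CCCCC1)C1=C(O)C(C)(C)C(=O)C(C)(C)C1=O
F4 | step 4 | (1S,2S,4S)-2-(hydroxymethyl)-3,3-dimethyl-1-(triethylsilyloxy)bicyclo[2.2.1]heptan-2-ol | OC[C@@]1(O)C(C)(C)[C@H]2CC[C@]1(O[Si](CC)(CC)CC)C2
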